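**Retrosynthetic overview**
- The target is opened at two places: the aryl O–SO3H bond (late phenol sulfation) and a temporary CH2 bridge between spermidine N1 and N4 (removed last).
- The bridged macrolactam comes from a seco amino acid in one flask: formaldehyde closes a hexahydropyrimidine across N1/N4, then the ring N1–H is acylated by the ring-B cinnamic acid to close the macrocycle.
- The seco amino acid comes from global BBr3 deprotection (O-methyl and two Boc groups) of a diaryl ether acid, made by Ullmann C–O coupling of an isoferuloyl amide phenol and (E)-4-bromocinnamic acid.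
- The amide comes from isoferulic acid and N1,N4-bis-Boc-spermidine (free N8 amine).
- Ring order: benzene rings A and B are bought; the hexahydropyrimidine and the 24-membered macrocycle form together in the key step; the hexahydropyrimidine is opened again in the last step.

Assumption: the target has no stereocentre (its only stereo-elements are the two E alkenes), so the E,E isomer drawn is the goal; the hydrogen sulfate is isolated as its inner salt with the secondary amine.

**Route**

Step 1
Reactants: 1 isoferulic acid, (E)-3-(3-hydroxy-4-methoxyphenyl)prop-2-enoic acid; 2 N1,N4-bis-Boc-spermidine, tert-butyl N-(4-aminobutyl)-N-[3-(tert-butoxycarbonylamino)propyl]carbamate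
Product: 3 N8-isoferuloyl-N1,N4-bis-Boc-spermidine (E-cinnamamide on N8, free 3-OH, 4-OMe)
Conditions: DIC, HOBt, DMF, 0 °C → rt
Reagents that add atoms: none
Why: Carbodiimide/HOBt amidation, in which the only free amine of 2 (primary N8) aminolyses the OBt ester far faster than the unprotected phenol is acylated, and the E alkene of 1 is untouched.

Step 2
Reactants: 3 N8-isoferuloyl-N1,N4-bis-Boc-spermidine; 4 (E)-4-bromocinnamic acid, (E)-3-(4-bromophenyl)prop-2-enoic acid
Product: 5 diaryl ether acid, (E)-3-[4-[2-methoxy-5-[(E)-3-oxo-3-[[4-[Boc-[3-(Boc-amino)propyl]amino]butyl]amino]prop-1-enyl]phenoxy]phenyl]prop-2-enoic acid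
Conditions: CuI (10 mol%), picolinic acid (20 mol%), K3PO4 (3.5 equiv), DMSO, 90 °C
Reagents that add atoms: none
Why: Ullmann-type copper-catalysed diaryl ether coupling, whose picolinic acid ligand system accepts ortho-substituted phenols, prefers phenoxide O-arylation over carbamate or amide N–H arylation, and tolerates the bromide partner as its carboxylate when extra base is present, while both E alkenes survive.

Step 3
Reactants: 5 diaryl ether acid
Product: 6 seco amino acid, (E)-3-[4-[5-[(E)-3-[[4-(3-aminopropylamino)butyl]amino]-3-oxoprop-1-enyl]-2-hydroxyphenoxy]phenyl]prop-2-enoic acid (isolated as the zwitterion after C18 chromatography)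
Conditions: BBr3 (8 equiv), CH2Cl2, −78 → 0 °C; then H2O
Reagents that add atoms: none
Why: Lewis-acid ether cleavage, in which BBr3 demethylates the aryl methyl ether and removes both Boc groups in one flask, while the diaryl ether, the amide, the acid and the two deactivated cinnamoyl alkenes are inert at or below 0 °C.

Step 4
Reactants: 6 seco amino acid
Product: 8 N1,N4-methylene-bridged macrolactam phenol (the target without its sulfate, carrying a 3-acyl-1-alkylhexahydropyrimidine inside the macrocycle), via hexahydropyrimidine seco acid 7 (not isolated)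
Conditions: 37% aq. CH2O (1.05 equiv), iPr2NEt, DMF, 0 °C → rt; then dilute to 1 mM, DEPBT (2 equiv), iPr2NEt, rt → 40 °C
Reagents that add atoms: formaldehyde, C=O
Why: Proposed new method: one-flask Mannich-type aminalization/macrolactamization, in which formaldehyde first condenses with the 1,3-diamine unit (N1H2/N4H) to give the six-membered hexahydropyrimidine, turning N4 into an unreactive tertiary amine and leaving the ring N1–H as the only acylatable nitrogen, so that DEPBT activation of the ring-B cinnamic acid at 1 mM closes the macrocycle regiospecifically at N1 without acylating the phenol and without touching either E alkene (no stereocentre is created); the closest known reaction types are the formaldehyde masking of spermidine as its hexahydropyrimidine followed by N-acylation of the ring N–H, and organophosphorus-mediated macrolactamization of seco amino acids.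

Step 5
Reactants: 8 N1,N4-methylene-bridged macrolactam phenol
Product: 10 target (CID124202369, E,E-macrocyclic spermidine bis-cinnamamide aryl hydrogen sulfate, isolated as the inner salt by C18 chromatography), via aryl sulfate aminal 9 (not isolated)
Conditions: SO3·pyridine (4 equiv), pyridine, 40 °C; then H2O (quench), malonic acid (10 equiv), EtOH, reflux
Reagents that add atoms: sulfur trioxide–pyridine complex, [O-]S(=O)(=O)[n+]1ccccc1
Why: Phenol O-sulfation with SO3·pyridine hits the only free OH because N4 is still a tertiary aminal nitrogen and N1/N8 are amides, and the N-acyl aminal is then opened by Knoevenagel-type scavenging of formaldehyde with malonic acid in pyridine/ethanol (the standard unmasking of hexahydropyrimidine-protected acylspermidines), a pyridine-buffered medium in which the aryl sulfate monoester is stable.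

**Compound list**

1 | isoferulic acid, (E)-3-(3-hydroxy-4-methoxyphenyl)prop-2-enoic acid | COc1ccc(/C=C/C(=O)O)cc1O | starting material
2 | N1,N4-bis-Boc-spermidine, tert-butyl N-(4-aminobutyl)-N-[3-(tert-butoxycarbonylamino)propyl]carbamate | NCCCCN(CCCNC(=O)OC(C)(C)C)C(=O)OC(C)(C)C | starting material
3 | N8-isoferuloyl-N1,N4-bis-Boc-spermidine, tert-butyl N-[3-(tert-butoxycarbonylamino)propyl]-N-[4-[[(E)-3-(3-hydroxy-4-methoxyphenyl)prop-2-enoyl]amino]butyl]carbamate | COc1ccc(/C=C/C(=O)NCCCCN(CCCNC(=O)OC(C)(C)C)C(=O)OC(C)(C)C)cc1O | intermediate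
4 | (E)-4-bromocinnamic acid, (E)-3-(4-bromophenyl)prop-2-enoic acid | OC(=O)/C=C/c1ccc(Br)cc1 | starting material
5 | diaryl ether acid, (E)-3-[4-[2-methoxy-5-[(E)-3-oxo-3-[[4-[Boc-[3-(Boc-amino)propyl]amino]butyl]amino]prop-1-enyl]phenoxy]phenyl]prop-2-enoic acid | COc1ccc(/C=C/C(=O)NCCCCN(CCCNC(=O)OC(C)(C)C)C(=O)OC(C)(C)C)cc1Oc1ccc(/C=C/C(=O)O)cc1 | intermediate
6 | seco amino acid, (E)-3-[4-[5-[(E)-3-[[4-(3-aminopropylamino)butyl]amino]-3-oxoprop-1-enyl]-2-hydroxyphenoxy]phenyl]prop-2-enoic acid | Oc1ccc(/C=C/C(=O)NCCCCNCCCN)cc1Oc1ccc(/C=C/C(=O)O)cc1 | intermediate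
7 | hexahydropyrimidine seco acid, (E)-3-[4-[5-[(E)-3-[[4-(1,3-diazinan-1-yl)butyl]amino]-3-oxoprop-1-enyl]-2-hydroxyphenoxy]phenyl]prop-2-enoic acid | Oc1ccc(/C=C/C(=O)NCCCCN2CCCNC2)cc1Oc1ccc(/C=C/C(=O)O)cc1 | intermediate
8 | N1,N4-methylene-bridged macrolactam phenol (target without sulfate; CH2 joins the coumaroyl amide N1 and the central N4 as a hexahydropyrimidine; both alkenes E) | O=C1/C=C/c2ccc(O)c(c2)Oc2ccc(cc2)/C=C/C(=O)N2CCCN(C2)CCCCN1 | intermediate
9 | aryl hydrogen sulfate of 8 (N1,N4-methylene bridge still in place; both alkenes E) | O=C1/C=C/c2ccc(OS(=O)(=O)O)c(c2)Oc2ccc(cc2)/C=C/C(=O)N2CCCN(C2)CCCCN1 | intermediate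
10 | CID124202369, macrocyclic N8-(3-aryloxy-4-sulfooxy-E-cinnamoyl)-N1-(4-aryloxy-E-cinnamoyl)spermidine with free N4–H | O=C1/C=C/c2ccc(OS(=O)(=O)O)c(c2)Oc2ccc(cc2)/C=C/C(=O)NCCCNCCCCN1 | target

**Step count and risks**

Total step count: 5. Longest linear sequence: 5 steps (1 or 2 → 10).

The three steps most likely to fail:

Step 4 (key step). The aminal N–H may be acylated too slowly at 1 mM, giving oligomers. The fallback closes the macrocycle at a C–C bond instead and sets out from 3. Ullmann coupling of 3 with excess 1,4-diiodobenzene (CuI, picolinic acid, K3PO4, DMSO, 90 °C) gives the 4-iodophenyl ether of 3 F1. BBr3 (CH2Cl2, −78 → 0 °C, then H2O) removes the methyl and both Boc groups to give the amino phenol aryl iodide F2. Aqueous CH2O converts this to the hexahydropyrimidine aryl iodide F3, which is acylated in the same flask on the ring N–H with acryloyl chloride (NaHCO3, CH2Cl2/H2O, 0 °C) to give the N1-acryloyl hexahydropyrimidine aryl iodide F4. An intramolecular Mizoroki–Heck reaction (Pd(OAc)2, P(o-tol)3, Et3N, DMF, 1 mM, 100 °C) then forms the ring-B aryl–vinyl bond E-selectively and comes back to the route at 8.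

Step 2. The free carboxylate of 4 or the carbamate N–H of 3 may interfere with the copper catalyst. The fallback builds the ring-B cinnamic acid after the ether bond and sets out from 3. SNAr with 4-fluorobenzaldehyde (Cs2CO3, DMSO, 90 °C) gives the 4-formylphenyl ether of 3 F5. Knoevenagel–Doebner condensation with malonic acid (pyridine, cat. piperidine, 90 °C) then gives the E-cinnamic acid and comes back to the route at 5.

Step 5. SO3 may be held on the aminal nitrogen, or the unprotected sulfate may be lost or hard to handle during the aminal opening. The fallback carries the sulfate as a neutral protected diester and sets out from 8. 2,2,2-Trichloroethyl chlorosulfate (Et3N, DMAP, THF, 0 °C → rt) gives the 2,2,2-trichloroethyl sulfate diester of 8 F6. Malonic acid in pyridine/EtOH at reflux opens the aminal to the 2,2,2-trichloroethyl sulfate diester of 10 F7. Zn dust with HCO2NH4 in MeOH at rt removes the trichloroethyl group without reducing the alkenes and comes back to the route at 10.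

**Further compounds**

F1 | step 4 | 4-iodophenyl ether of 3, tert-butyl N-[3-(tert-butoxycarbonylamino)propyl]-N-[4-[[(E)-3-[3-(4-iodophenoxy)-4-methoxyphenyl]prop-2-enoyl]amino]butyl]carbamate | COc1ccc(/C=C/C(=O)NCCCCN(CCCNC(=O)OC(C)(C)C)C(=O)OC(C)(C)C)cc1Oc1ccc(I)cc1
F2 | step 4 | amino phenol aryl iodide, (E)-N-[4-(3-aminopropylamino)butyl]-3-[4-hydroxy-3-(4-iodophenoxy)phenyl]prop-2-enamide | Oc1ccc(/C=C/C(=O)NCCCCNCCCN)cc1Oc1ccc(I)cc1
F3 | step 4 | hexahydropyrimidine aryl iodide, (E)-N-[4-(1,3-diazinan-1-yl)butyl]-3-[4-hydroxy-3-(4-iodophenoxy)phenyl]prop-2-enamide | Oc1ccc(/C=C/C(=O)NCCCCN2CCCNC2)cc1Oc1ccc(I)cc1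
F4 | step 4 | N1-acryloyl hexahydropyrimidine aryl iodide, (E)-N-[4-(3-acryloyl-1,3-diazinan-1-yl)butyl]-3-[4-hydroxy-3-(4-iodophenoxy)phenyl]prop-2-enamide | Oc1ccc(/C=C/C(=O)NCCCCN2CCCN(C(=O)C=C)C2)cc1Oc1ccc(I)cc1
F5 | step 2 | 4-formylphenyl ether of 3, tert-butyl N-[3-(tert-butoxycarbonylamino)propyl]-N-[4-[[(E)-3-[3-(4-formylphenoxy)-4-methoxyphenyl]prop-2-enoyl]amino]butyl]carbamate | COc1ccc(/C=C/C(=O)NCCCCN(CCCNC(=O)OC(C)(C)C)C(=O)OC(C)(C)C)cc1Oc1ccc(C=O)cc1
F6 | step 5 | 2,2,2-trichloroethyl sulfate diester of 8 | O=C1/C=C/c2ccc(OS(=O)(=O)OCC(Cl)(Cl)Cl)c(c2)Oc2ccc(cc2)/C=C/C(=O)N2CCCN(C2)CCCCN1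
F7 | step 5 | 2,2,2-trichloroethyl sulfate diester of 10 | O=C1/C=C/c2ccc(OS(=O)(=O)OCC(Cl)(Cl)Cl)c(c2)Oc2ccc(cc2)/C=C/C(=O)NCCCNCCCCN1
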